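## Retrosynthetic overview

1. Both benzene rings are bought: syringaldehyde 1 (masked as its MOM ether 2) and methyl dihydroferulate 3. The only ring built is the dihydrofuran, and it is closed last.
2. Aryl C–C disconnection ortho to the phenol OH: the C3–CH2O arm comes from silyloxyacetaldehyde 4, giving saligenol 5 and then sulfone 6, the latent o-quinone methide 7.
3. Key disconnection, C2–C3: the electrophilic benzylic carbon of 7 is joined to the carbonyl carbon of 2, used as a chiral-carbene-bound acyl anion, to give (R)-ketone 8. Two natively electrophilic carbons are joined and C3 is set here.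
4. Ring closure, O1–C2: reduction of 8 to carbinol 9, then acid-mediated capture of the benzylic cation by the phenol with loss of MOM and TBS, gives the trans-(2S,3R) target 10.

Assumption: 3 and 4 are bought as catalogue compounds, and because the sense of induction of the chiral carbene cannot be predicted with confidence, the (5aS,10bR) antipode is written and its mirror image is used if it delivers ent-8.

## Route

Step 1
Reactants: 1 syringaldehyde (4-hydroxy-3,5-dimethoxybenzaldehyde)
Product: 2 3,5-dimethoxy-4-(methoxymethoxy)benzaldehyde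
Conditions: MOMCl (1.3 equiv), K2CO3 (2 equiv), acetone, 0 °C → rt
Reagents that add atoms: chloromethyl methyl ether, COCCl
Why: Williamson-type O-alkylation of the acidic phenol with the reactive α-chloro ether masks the OH that would otherwise deactivate the aldehyde as its phenolate and trap the o-quinone methide in step 4; no stereocenter is formed.

Step 2
Reactants: 3 methyl 3-(4-hydroxy-3-methoxyphenyl)propanoate; 4 (tert-butyldimethylsilyloxy)acetaldehyde
Product: 5 methyl 3-[3-(2-{[tert-butyl(dimethyl)silyl]oxy}-1-hydroxyethyl)-4-hydroxy-5-methoxyphenyl]propanoate (racemic)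
Conditions: EtMgBr (1.0 equiv), Et2O, 0 °C; solvent exchange to CH2Cl2; 4 (1.2 equiv), rt, 16 h; aq NH4Cl
Reagents that add atoms: none
Why: Casiraghi-type ortho-specific hydroxyalkylation, in which the bromomagnesium phenolate of 3 chelates the α-silyloxy aldehyde and delivers it through a six-membered transition state to the only free position ortho to oxygen while leaving the methyl ester untouched; the new carbinol center is racemic and is erased in step 4.

Step 3
Reactants: 5 methyl 3-[3-(2-{[tert-butyl(dimethyl)silyl]oxy}-1-hydroxyethyl)-4-hydroxy-5-methoxyphenyl]propanoate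
Product: 6 methyl 3-[3-(2-{[tert-butyl(dimethyl)silyl]oxy}-1-[(4-methylphenyl)sulfonyl]ethyl)-4-hydroxy-5-methoxyphenyl]propanoate (racemic)
Conditions: p-TolSO2H (1.3 equiv), CH2Cl2, rt
Reagents that add atoms: p-toluenesulfinic acid, Cc1ccc(cc1)S(=O)O
Why: Acid-promoted SN1-type substitution of the o-hydroxybenzylic alcohol by the soft sulfinate S-nucleophile gives the bench-stable 2-(1-sulfonylalkyl)phenol that is the standard latent o-quinone methide; the center stays racemic and is erased in step 4.

Step 4
Reactants: 6 methyl 3-[3-(2-{[tert-butyl(dimethyl)silyl]oxy}-1-[(4-methylphenyl)sulfonyl]ethyl)-4-hydroxy-5-methoxyphenyl]propanoate; 2 3,5-dimethoxy-4-(methoxymethoxy)benzaldehyde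
Product: 8 methyl 3-{3-[(2R)-1-{[tert-butyl(dimethyl)silyl]oxy}-3-[3,5-dimethoxy-4-(methoxymethoxy)phenyl]-3-oxopropan-2-yl]-4-hydroxy-5-methoxyphenyl}propanoate, via o-quinone methide 7 (not isolated)
Conditions: (5aS,10bR)-2-(pentafluorophenyl)-5a,10b-dihydro-4H,6H-indeno[2,1-b][1,2,4]triazolo[4,3-d][1,4]oxazin-2-ium tetrafluoroborate (C18H11BF9N3O, 20 mol %), Cs2CO3 (1.2 equiv), 2 (1.5 equiv), 4 Å molecular sieves, CH2Cl2, −20 → 0 °C; cold pH 7 buffer (KH2PO4/K2HPO4) quench
Reagents that add atoms: none
Why: Proposed new method: Cs2CO3 triggers 1,4-elimination of sulfinate from 6 to give o-quinone methide 7, whose benzylic carbon is attacked by the nucleophilic Breslow intermediate (acyl anion equivalent) formed from aldehyde 2 and the chiral aminoindanol-derived triazolylidene, so that the C2–C3 bond forms on one enantiotopic face of 7 and sets the future C3 as (R), rearomatisation makes the addition irreversible, and the product is held as its cesium phenolate/cyclic lactolate, which disfavours enolisation of the new α-aryl ketone; the closest known reactions are the racemic thiazolium-catalysed acyl anion addition to o-quinone methides and the enantioselective intermolecular Stetter reaction.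

Step 5
Reactants: 8 methyl 3-{3-[(2R)-1-{[tert-butyl(dimethyl)silyl]oxy}-3-[3,5-dimethoxy-4-(methoxymethoxy)phenyl]-3-oxopropan-2-yl]-4-hydroxy-5-methoxyphenyl}propanoate
Product: 10 methyl 3-[(2S,3R)-2-(4-hydroxy-3,5-dimethoxyphenyl)-3-(hydroxymethyl)-7-methoxy-2,3-dihydro-1-benzofuran-5-yl]propanoate, via benzylic alcohol 9 (not isolated)
Conditions: NaBH4, CeCl3·7H2O, MeOH, −40 °C; then HCl (3 M in MeOH), 0 °C → rt
Reagents that add atoms: none
Why: Luche reduction converts the enolisable α-aryl ketone to carbinol 9 at low temperature without epimerising C3 (the carbinol epimer ratio is irrelevant), and methanolic HCl then removes the MOM and TBS groups and ionises the electron-rich benzylic alcohol to a p-oxybenzyl cation that the phenol captures in a reversible SN1 cycloetherification, which gives the thermodynamically preferred 2,3-trans ring and so sets C2 as (S) from C3 (R).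

## Compound list

1 | syringaldehyde (4-hydroxy-3,5-dimethoxybenzaldehyde) | O=Cc1cc(OC)c(O)c(OC)c1 | starting material
2 | 3,5-dimethoxy-4-(methoxymethoxy)benzaldehyde | O=Cc1cc(OC)c(OCOC)c(OC)c1 | intermediate
3 | methyl 3-(4-hydroxy-3-methoxyphenyl)propanoate (methyl dihydroferulate) | COC(=O)CCc1ccc(O)c(OC)c1 | starting material
4 | (tert-butyldimethylsilyloxy)acetaldehyde | O=CCO[Si](C)(C)C(C)(C)C | starting material
5 | methyl 3-[3-(2-{[tert-butyl(dimethyl)silyl]oxy}-1-hydroxyethyl)-4-hydroxy-5-methoxyphenyl]propanoate (racemic) | COC(=O)CCc1cc(OC)c(O)c(c1)C(O)CO[Si](C)(C)C(C)(C)C | intermediate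
6 | methyl 3-[3-(2-{[tert-butyl(dimethyl)silyl]oxy}-1-[(4-methylphenyl)sulfonyl]ethyl)-4-hydroxy-5-methoxyphenyl]propanoate (racemic) | COC(=O)CCc1cc(OC)c(O)c(c1)C(CO[Si](C)(C)C(C)(C)C)S(=O)(=O)c1ccc(C)cc1 | intermediate
7 | methyl 3-[3-(2-{[tert-butyl(dimethyl)silyl]oxy}ethylidene)-5-methoxy-4-oxocyclohexa-1,5-dien-1-yl]propanoate (o-quinone methide, alkene geometry not defined) | COC(=O)CCC1=CC(=CCO[Si](C)(C)C(C)(C)C)C(=O)C(OC)=C1 | intermediate (not isolated)
8 | methyl 3-{3-[(2R)-1-{[tert-butyl(dimethyl)silyl]oxy}-3-[3,5-dimethoxy-4-(methoxymethoxy)phenyl]-3-oxopropan-2-yl]-4-hydroxy-5-methoxyphenyl}propanoate | COC(=O)CCc1cc(OC)c(O)c(c1)[C@H](CO[Si](C)(C)C(C)(C)C)C(=O)c1cc(OC)c(OCOC)c(OC)c1 | intermediate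
9 | methyl 3-{3-[(2R)-1-{[tert-butyl(dimethyl)silyl]oxy}-3-[3,5-dimethoxy-4-(methoxymethoxy)phenyl]-3-hydroxypropan-2-yl]-4-hydroxy-5-methoxyphenyl}propanoate (mixture of epimers at the carbinol carbon) | COC(=O)CCc1cc(OC)c(O)c(c1)[C@H](CO[Si](C)(C)C(C)(C)C)C(O)c1cc(OC)c(OCOC)c(OC)c1 | intermediate (not isolated)
10 | methyl 3-[(2S,3R)-2-(4-hydroxy-3,5-dimethoxyphenyl)-3-(hydroxymethyl)-7-methoxy-2,3-dihydro-1-benzofuran-5-yl]propanoate | COC(=O)CCc1cc(OC)c2c(c1)[C@H](CO)[C@@H](c1cc(OC)c(O)c(OC)c1)O2 | target

## Step count and risks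

Total steps: 5. Longest linear sequence: 4 (steps 2, 3, 4 and 5, from 3 to 10).

Most likely to fail, in order:

Step 4. The enantioselective acyl anion addition may give low ee, the α-aryl ketone may racemise under base, or 7 may tautomerise to the o-hydroxystyryl enol ether before it is trapped. The fallback gives up catalyst control in the C–C bond formation and sets the stereocenter by dynamic kinetic resolution. Setting out from 6 and 2, the same o-quinone methide acylation is run with the achiral 3-benzyl-5-(2-hydroxyethyl)-4-methylthiazolium chloride (C13H16ClNOS, 20 mol %) and Cs2CO3 in CH2Cl2 at rt to give the racemic ketone F1. Its α-aryl C–H racemises readily, and this ketone is reduced by asymmetric transfer hydrogenation with the divalent ruthenium complex RuCl[(S,S)-TsDPEN](p-cymene) (C31H35ClN2O2RuS, TsDPEN = N-(p-toluenesulfonyl)-1,2-diphenylethylenediamine monoanion) in HCO2H/Et3N (5:2) at 40 °C. The (R)-ketone is expected to be the Felkin-matched, fast-reacting enantiomer for this (S)-carbinol-selective catalyst, so the product is the (2R,3S)-alcohol F2, a single epimer of 9. This alcohol comes back to the route at 10 on treatment with 3 M HCl in MeOH, as in the second half of step 5.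

Step 2. The magnesium phenolate may react sluggishly with the enolisable aldehyde or condense further to diarylmethanes. The fallback is a boron-templated (Nagata) condensation. Setting out from 3 and 4, PhB(OH)2 (1.1 equiv) and catalytic propanoic acid in toluene at reflux with a Dean–Stark trap give the benzodioxaborin F3, in which boron ties phenol oxygen and aldehyde together and enforces ortho attack. Transesterification of this boronate with propane-1,3-diol in THF at rt releases saligenol 5, where the route is rejoined.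

Step 5. The acid stage may give some cis isomer, or cyclodehydrate unreduced ketone to the 2-arylbenzofuran, or open the product ring on prolonged exposure. The fallback closes the ring by a stereospecific SN2 reaction under neutral conditions. Setting out from 8, reagent-controlled reduction with 1-methyl-3,3-diphenyltetrahydro-1H,3H-pyrrolo[1,2-c][1,3,2]oxazaborole (C18H20BNO, 20 mol %, enantiomer chosen for the drawn carbinol configuration) and BH3·SMe2 in THF at −20 °C gives the (2R,3R)-alcohol F4. Mitsunobu etherification (PPh3, diisopropyl azodicarboxylate, THF, 0 °C) inverts the carbinol carbon and gives the MOM/TBS-protected (2S,3R)-dihydrobenzofuran F5. Brief treatment of this ether with 3 M HCl in MeOH at rt removes both protecting groups and returns to the route at 10.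

Further compounds

F1 | step 4 | methyl 3-{3-[1-{[tert-butyl(dimethyl)silyl]oxy}-3-[3,5-dimethoxy-4-(methoxymethoxy)phenyl]-3-oxopropan-2-yl]-4-hydroxy-5-methoxyphenyl}propanoate (racemic) | COC(=O)CCc1cc(OC)c(O)c(c1)C(CO[Si](C)(C)C(C)(C)C)C(=O)c1cc(OC)c(OCOC)c(OC)c1
F2 | step 4 | methyl 3-{3-[(2R,3S)-1-{[tert-butyl(dimethyl)silyl]oxy}-3-[3,5-dimethoxy-4-(methoxymethoxy)phenyl]-3-hydroxypropan-2-yl]-4-hydroxy-5-methoxyphenyl}propanoate | COC(=O)CCc1cc(OC)c(O)c(c1)[C@H](CO[Si](C)(C)C(C)(C)C)[C@H](O)c1cc(OC)c(OCOC)c(OC)c1
F3 | step 2 | methyl 3-[4-({[tert-butyl(dimethyl)silyl]oxy}methyl)-8-methoxy-2-phenyl-4H-1,3,2-benzodioxaborin-6-yl]propanoate (racemic) | COC(=O)CCc1cc(OC)c2OB(c3ccccc3)OC(CO[Si](C)(C)C(C)(C)C)c2c1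
F4 | step 5 | methyl 3-{3-[(2R,3R)-1-{[tert-butyl(dimethyl)silyl]oxy}-3-[3,5-dimethoxy-4-(methoxymethoxy)phenyl]-3-hydroxypropan-2-yl]-4-hydroxy-5-methoxyphenyl}propanoate | COC(=O)CCc1cc(OC)c(O)c(c1)[C@H](CO[Si](C)(C)C(C)(C)C)[C@@H](O)c1cc(OC)c(OCOC)c(OC)c1
F5 | step 5 | methyl 3-[(2S,3R)-3-({[tert-butyl(dimethyl)silyl]oxy}methyl)-2-[3,5-dimethoxy-4-(methoxymethoxy)phenyl]-7-methoxy-2,3-dihydro-1-benzofuran-5-yl]propanoate | COC(=O)CCc1cc(OC)c2c(c1)[C@H](CO[Si](C)(C)C(C)(C)C)[C@@H](c1cc(OC)c(OCOC)c(OC)c1)O2
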